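The constants used here are made up; the rest is arithmetic.

The starting complex cannot all react in this flask. Every starting complex that reacts costs at least one incoming ligand, and a pair held in the idle adduct costs two between them. There is 6.00 mM of that ligand against 10 mM of starting complex, so the incoming ligand is the limiting reagent and the ceiling is 60.0%.

starting complex 10 mM; incoming ligand 6.00 mM; leaving ligand 50.0 mM (fed, over 0.40 s); time 2.0 min

    starting complex + incoming ligand ⇌ leaving ligand + complex with one exchanged (K1 = 100, k1 = 60 L mol⁻¹ s⁻¹)
    complex with one exchanged + incoming ligand ⇌ leaving ligand + complex with two exchanged (K2 = 3.0, k2 = 76 L mol⁻¹ s⁻¹)
    complex with two exchanged + incoming ligand ⇌ leaving ligand + complex with three exchanged (K3 = 3.3, k3 = 130 L mol⁻¹ s⁻¹)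
    starting complex + complex with two exchanged ⇌ idle adduct, settled at all times (K4 = 210 L mol⁻¹)

- in percentages every species weighs as the starting complex in it: one idle adduct counts as two
- for complex with two exchanged the idle adduct is counted in
- in an amount of complex with two exchanged, one idle adduct counts as one complex with two exchanged
- the reaction counts as stopped when no species that holds the starting complex changes by six tenths of a point or more over the second half of the time
- what has gone from starting complex into another species counts as reacted, even if it can come back
- run time (flask): 2.0 min

* at 2.0 min, what has stopped the reaction, if anything has (forward and back rates have come level / the incoming ligand has run out first / it is still moving / all of the starting complex has reacted)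
* share of the starting complex used up at 2.0 min
* complex with two exchanged at 2.0 min, in percent of the starting complex charged

The feed lasts 0.40 s. That is shorter than 1.9 s, the half-life of starting complex by the forward rate of the first exchange at the charges, so I count the leaving ligand as present from the start. That half-life is short against 2.0 min, so I expect forward and back rates to have come level. I therefore need a balance, not a rate.

The charged leaving ligand divided by the first equilibrium constant, 100, gives 0.500 mM. I call this the level: the free incoming ligand at which starting complex and complex with one exchanged stand equal. At balance, complex with one exchanged over starting complex equals free incoming ligand over the level.

Now I write the balance of the incoming ligand. Let y be the complex with one exchanged formed, with the later steps left out. Free ligand is its charge minus y, and starting complex is its charge minus y. So (ligand charge − y)(starting charge − y) = level × y. This quadratic gives y = 5.41 mM.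

One link I can reforge by hand is the level: each exchange releases a leaving ligand. Adding y raises the level to 0.554 mM, and y becomes 5.36 mM. I commit to 53.6% used up. My reckoning stops at the first exchange, so it gives no figure for complex with two exchanged.

The forecast says forward and back rates have come level, 52.6% used up and 2.9% complex with two exchanged, because “the system relaxes within several seconds”. My conversion stands 1 percentage point above it.

The flask gives forward and back rates have come level, with 52.8% used up and 2.95% complex with two exchanged, adduct counted in. Starting complex already stands at 47.3% after 0.400 min, and a run ten times as long changes the conversion by nothing. This flask is a balance, and more time gains it no product.

Take the neighbouring flask with 17 mM of starting complex, all else the same. Its incoming ligand charge is unchanged, so I keep the level at 0.554 mM. The same quadratic gives y = 5.72 mM, which is 33.6% of that charge. That neighbouring flask ends with 33.3% used up and 4.3% of its incoming ligand left.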